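The route rests on cutting the C9–C10 bond of ring B (labdane numbering). C10, the methyl-bearing quaternary carbon shared by rings A and B and bonded to C9, is made from a ring A C1=C10 alkene. Hydrogen-atom transfer to C1 gives the tertiary C10 radical, which closes ring B onto a tethered enoate and sets C9 and C10 of the trans-decalin in one operation. The precursor is an enantiopure cyclohexene carrying C4 and C5. Its C5 arm ends in an (E)-enoate whose C8 carbonyl is masked as a dioxolane. The C19 oxygen travels as a TBS ether, because an acetate would not survive the organolithium and hydride steps on either side.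

Key step: step 12

Assumption: labdane numbering is used for all intermediates, and the catalyst enantiomers in step 3 are the ones that give (R)-6; both hands of the pair are equally available.

Step 1
Reactants: 1 2-methylpropane-1,3-diol
Product: 2 rac-3-[(tert-butyldimethylsilyl)oxy]-2-methylpropan-1-ol
Conditions: TBSCl (1 equiv), imidazole, 1 (3 equiv), CH2Cl2, 0 °C
Reagents that add atoms: tert-butyldimethylsilyl chloride, C[Si](C)(Cl)C(C)(C)C
Why: Silyl ether formation with the cheap diol in excess favours the mono-ether, and the racemic stereocentre is of no consequence because step 3 flattens it.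

Step 2
Reactants: 2 rac-3-[(tert-butyldimethylsilyl)oxy]-2-methylpropan-1-ol
Product: 3 rac-3-[(tert-butyldimethylsilyl)oxy]-2-methylpropanal
Conditions: TEMPO (2,2,6,6-tetramethylpiperidin-1-oxyl, 10 mol %), PhI(OAc)2, CH2Cl2, rt
Reagents that add atoms: none
Why: Oxoammonium (TEMPO) oxidation stops at the aldehyde and is non-basic, so β-elimination of silanol is avoided.

Step 3
Reactants: 3 rac-3-[(tert-butyldimethylsilyl)oxy]-2-methylpropanal; 4 pent-1-en-3-one
Product: 6 (4R)-4-{[(tert-butyldimethylsilyl)oxy]methyl}-2,4-dimethylcyclohex-2-en-1-one, via keto aldehyde 5 (not isolated)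
Conditions: trans-cyclohexane-1,2-diamine (20 mol %; enantiomer chosen for (R)-6), trans-cyclohexane-1,2-dicarboxylic acid (20 mol %; matched enantiomer), toluene, rt; then KOH (20 mol %), EtOH, rt
Reagents that add atoms: none
Why: In this asymmetric Robinson annulation (enamine Michael addition, then aldol condensation) the primary amine turns the α-branched aldehyde into a planar enamine with CH2OTBS away from nitrogen, and attack on the ammonium-bound enone from one enamine face sets the C4 quaternary centre, which cannot epimerise afterwards.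

Step 4
Reactants: 6 (4R)-4-{[(tert-butyldimethylsilyl)oxy]methyl}-2,4-dimethylcyclohex-2-en-1-one
Product: 7 (1S,4R)-4-{[(tert-butyldimethylsilyl)oxy]methyl}-2,4-dimethylcyclohex-2-en-1-ol (OH cis to CH2OTBS)
Conditions: (R)-Me-CBS [(3aR)-1-methyl-3,3-diphenyltetrahydro-1H,3H-pyrrolo[1,2-c][1,3,2]oxazaborole, 20 mol %], BH3·SMe2, THF, −30 °C; MeOH, aqueous work-up
Reagents that add atoms: none
Why: In the Corey–Bakshi–Shibata reduction the methyl-bearing alkene arm acts as the large group, so reagent control gives the (1S) carbinol, and any (S)-6 carried over becomes a trans diastereomer that chromatography removes.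

Step 5
Reactants: 7 (1S,4R)-4-{[(tert-butyldimethylsilyl)oxy]methyl}-2,4-dimethylcyclohex-2-en-1-ol; 8 triethyl orthoacetate
Product: 10 ethyl 2-[(1S,6R)-6-{[(tert-butyldimethylsilyl)oxy]methyl}-2,6-dimethylcyclohex-2-en-1-yl]acetate, via ketene acetal 9 (not isolated)
Conditions: EtCO2H (10 mol %), neat in 8, 140 °C, EtOH distilled off
Reagents that add atoms: none
Why: The Johnson–Claisen rearrangement is suprafacial, so from the half-chair with pseudoaxial C1–O the C5–C6 bond forms on the face that carried oxygen (cis to CH2OTBS, anti to the pseudoaxial C4 methyl), which sets C5 and moves the alkene to C1=C10.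

Step 6
Reactants: 10 ethyl 2-[(1S,6R)-6-{[(tert-butyldimethylsilyl)oxy]methyl}-2,6-dimethylcyclohex-2-en-1-yl]acetate
Product: 11 2-[(1S,6R)-6-{[(tert-butyldimethylsilyl)oxy]methyl}-2,6-dimethylcyclohex-2-en-1-yl]ethan-1-ol
Conditions: LiAlH4, Et2O, 0 °C
Reagents that add atoms: none
Why: Hydride reduction of the ester leaves the silyl ether and the trisubstituted alkene untouched.

Step 7
Reactants: 11 2-[(1S,6R)-6-{[(tert-butyldimethylsilyl)oxy]methyl}-2,6-dimethylcyclohex-2-en-1-yl]ethan-1-ol
Product: 12 2-[(1S,6R)-6-{[(tert-butyldimethylsilyl)oxy]methyl}-2,6-dimethylcyclohex-2-en-1-yl]ethyl iodide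
Conditions: I2, PPh3, imidazole, CH2Cl2, 0 °C → rt
Reagents that add atoms: iodine, II
Why: Appel-type (Garegg–Samuelsson) iodination is an SN2 displacement at an unhindered primary carbon under buffered conditions.

Step 8
Reactants: 12 2-[(1S,6R)-6-{[(tert-butyldimethylsilyl)oxy]methyl}-2,6-dimethylcyclohex-2-en-1-yl]ethyl iodide; 13 1,3-dithiane
Product: 15 2-{2-[(1S,6R)-6-{[(tert-butyldimethylsilyl)oxy]methyl}-2,6-dimethylcyclohex-2-en-1-yl]ethyl}-1,3-dithiane, via 2-lithio-1,3-dithiane 14 (not isolated)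
Conditions: 13, n-BuLi, THF, −30 °C; then 12, −78 → 0 °C
Reagents that add atoms: none
Why: Corey–Seebach umpolung alkylation of a primary iodide brings in C8 at the ketone oxidation level.

Step 9
Reactants: 15 2-{2-[(1S,6R)-6-{[(tert-butyldimethylsilyl)oxy]methyl}-2,6-dimethylcyclohex-2-en-1-yl]ethyl}-1,3-dithiane
Product: 17 2-{2-[(1S,6R)-6-{[(tert-butyldimethylsilyl)oxy]methyl}-2,6-dimethylcyclohex-2-en-1-yl]ethyl}-1,3-dithiane-2-carbaldehyde, via lithiated dithiane 16 (not isolated)
Conditions: n-BuLi, THF, −20 °C; DMF, −78 → 0 °C; H2O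
Reagents that add atoms: N,N-dimethylformamide, CN(C)C=O
Why: A second Corey–Seebach metalation followed by formylation adds C9, and the tetrahedral adduct collapses only on work-up, so over-addition cannot occur.

Step 10
Reactants: 17 2-{2-[(1S,6R)-6-{[(tert-butyldimethylsilyl)oxy]methyl}-2,6-dimethylcyclohex-2-en-1-yl]ethyl}-1,3-dithiane-2-carbaldehyde; 18 methyl 2-(triphenylphosphoranylidene)acetate
Product: 19 methyl (E)-3-(2-{2-[(1S,6R)-6-{[(tert-butyldimethylsilyl)oxy]methyl}-2,6-dimethylcyclohex-2-en-1-yl]ethyl}-1,3-dithian-2-yl)prop-2-enoate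
Conditions: toluene, 80 °C
Reagents that add atoms: none
Why: Wittig olefination of a non-enolisable aldehyde with a stabilised ylide should give the (E)-enoate (C11, C12).

Step 11
Reactants: 19 methyl (E)-3-(2-{2-[(1S,6R)-6-{[(tert-butyldimethylsilyl)oxy]methyl}-2,6-dimethylcyclohex-2-en-1-yl]ethyl}-1,3-dithian-2-yl)prop-2-enoate
Product: 20 methyl (E)-3-(2-{2-[(1S,6R)-6-{[(tert-butyldimethylsilyl)oxy]methyl}-2,6-dimethylcyclohex-2-en-1-yl]ethyl}-1,3-dioxolan-2-yl)prop-2-enoate
Conditions: PhI(OCOCF3)2, HOCH2CH2OH (excess), MeCN, 0 °C; aq. NaHCO3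
Reagents that add atoms: ethylene glycol, OCCO
Why: In this oxidative dethioacetalisation the trivalent iodine reagent attacks sulfur far faster than either alkene and the glycol captures the thionium and oxocarbenium ions, so sulfur, which would poison the iron catalyst, is replaced by a small symmetrical dioxolane.

Step 12
Reactants: 20 methyl (E)-3-(2-{2-[(1S,6R)-6-{[(tert-butyldimethylsilyl)oxy]methyl}-2,6-dimethylcyclohex-2-en-1-yl]ethyl}-1,3-dioxolan-2-yl)prop-2-enoate
Product: 21 methyl (4R,5S,9S,10R)-19-[(tert-butyldimethylsilyl)oxy]-8,8-(ethylenedioxy)-13,14,15,16,17-pentanor-ent-labdan-12-oate (trans-decalin; axial C10 methyl; equatorial C9 CH2CO2Me arm)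
Conditions: Fe(acac)3 (50 mol %), PhSiH3 (3 equiv), EtOH/HOCH2CH2OH 5:1, 0.01 M, 60 °C
Reagents that add atoms: none
Why: Fe(acac)3 and PhSiH3 in ethanol produce a hydride of trivalent iron that hands a hydrogen atom to C1, the less substituted end of the electron-rich C1=C10 alkene, which leaves a nucleophilic tertiary radical on C10 with the C20 methyl already attached; the closest known reaction type is the iron-catalysed reductive olefin coupling, an intramolecular Giese addition started by metal-hydride hydrogen atom transfer. Ring B (C5–C6–C7–C8–C9–C10) closes in the 6-exo-trig mode by attack of C10 on C9, the β-carbon of the enoate, and the C11 radical next to the ester is then reduced by divalent iron and protonated by ethanol. C10 is controlled by ring A: in its chair the C5–C6 tether is equatorial, so a chair-like closure makes the C9–C10 bond equatorial and turns the methyl axial (trans fusion), while the axial trajectory that would lead to the cis fusion runs into the axial C4–CH2OTBS group. C9 is controlled by the same chair, which places the CH–CO2Me terminus pseudo-equatorial, and a minor axial epimer would be levelled by enolisation once the C8 ketone is free in step 16. The step needs chemoselective hydrogen transfer to C1=C10 in the presence of the enoate, secured by the much higher electron density of the trisubstituted alkene, and attack at C9 only, secured by the dioxolane, which removes the C8 carbonyl from conjugation so that the ester alone polarises the acceptor. High dilution keeps the closure ahead of intermolecular addition.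

Step 13
Reactants: 21 methyl (4R,5S,9S,10R)-19-[(tert-butyldimethylsilyl)oxy]-8,8-(ethylenedioxy)-13,14,15,16,17-pentanor-ent-labdan-12-oate
Product: 22 (4R,5S,9S,10R)-19-[(tert-butyldimethylsilyl)oxy]-8,8-(ethylenedioxy)-13,14,15,16,17-pentanor-ent-labdan-12-ol
Conditions: LiAlH4, THF, 0 °C
Reagents that add atoms: none
Why: Hydride reduction of the ester gives the C12 alcohol as the only free hydroxyl, since ketal and silyl ether are inert.

Step 14
Reactants: 22 (4R,5S,9S,10R)-19-[(tert-butyldimethylsilyl)oxy]-8,8-(ethylenedioxy)-13,14,15,16,17-pentanor-ent-labdan-12-ol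
Product: 23 (4R,5S,9S,10R)-19-[(tert-butyldimethylsilyl)oxy]-8,8-(ethylenedioxy)-12-iodo-13,14,15,16,17-pentanor-ent-labdane
Conditions: I2, PPh3, imidazole, CH2Cl2, 0 °C → rt
Reagents that add atoms: iodine, II
Why: Appel-type iodination at the primary C12 proceeds under imidazole buffering that the ketal tolerates.

Step 15
Reactants: 23 (4R,5S,9S,10R)-19-[(tert-butyldimethylsilyl)oxy]-8,8-(ethylenedioxy)-12-iodo-13,14,15,16,17-pentanor-ent-labdane; 24 4-bromofuran-2(5H)-one
Product: 26 (4R,5S,9S,10R)-19-[(tert-butyldimethylsilyl)oxy]-8,8-(ethylenedioxy)-17-nor-ent-labd-13-en-15,16-olide, via alkylzinc iodide 25 (not isolated)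
Conditions: Zn dust, LiCl, THF, 40 °C; then 24, Pd(OAc)2 (5 mol %), SPhos (2-dicyclohexylphosphino-2′,6′-dimethoxybiphenyl, 10 mol %), THF, rt
Reagents that add atoms: none
Why: In this Negishi cross-coupling the non-basic primary alkylzinc iodide tolerates ketal, silyl ether and lactone, the electron-poor C–Br bond adds quickly to zerovalent palladium, and the bulky biaryl phosphine favours reductive elimination over β-hydride elimination, so the C12–C13 bond and the complete butenolide arrive together.

Step 16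
Reactants: 26 (4R,5S,9S,10R)-19-[(tert-butyldimethylsilyl)oxy]-8,8-(ethylenedioxy)-17-nor-ent-labd-13-en-15,16-olide
Product: 27 (4R,5S,9S,10R)-19-hydroxy-8-oxo-17-nor-ent-labd-13-en-15,16-olide
Conditions: 2 M aq. HCl/THF 1:3, 40 °C
Reagents that add atoms: water, O
Why: Acid hydrolysis removes dioxolane and TBS ether in one operation, the butenolide is acid-stable, and C9, now α to the ketone, already holds its side chain in the thermodynamically preferred equatorial position.

Step 17
Reactants: 27 (4R,5S,9S,10R)-19-hydroxy-8-oxo-17-nor-ent-labd-13-en-15,16-olide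
Product: 28 (4R,5S,9S,10R)-19-acetoxy-8-oxo-17-nor-ent-labd-13-en-15,16-olide
Conditions: Ac2O, pyridine, 4-(dimethylamino)pyridine (cat.), CH2Cl2, rt
Reagents that add atoms: acetic anhydride, CC(=O)OC(C)=O
Why: Nucleophile-catalysed acylation of the only hydroxyl group installs the acetate under conditions too mild to enolise the butenolide.

Step 18
Reactants: 28 (4R,5S,9S,10R)-19-acetoxy-8-oxo-17-nor-ent-labd-13-en-15,16-olide
Product: 29 (4R,5S,9R,10S)-19-acetoxy-ent-labda-8(17),13-dien-15,16-olide (target)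
Conditions: CH2Br2, Zn, TiCl4, THF, −40 → 5 °C (reagent pre-formed); then 28, CH2Cl2, 0 °C → rt
Reagents that add atoms: dibromomethane, BrCBr
Why: In the Takai–Lombardo methylenation the gem-dizinc/titanium reagent is non-basic and reacts with ketones much faster than with esters or lactones, so C9 is not epimerised and acetate and butenolide survive.

Compound list
1 | 2-methylpropane-1,3-diol | CC(CO)CO | starting material
2 | rac-3-[(tert-butyldimethylsilyl)oxy]-2-methylpropan-1-ol | CC(CO)CO[Si](C)(C)C(C)(C)C | intermediate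
3 | rac-3-[(tert-butyldimethylsilyl)oxy]-2-methylpropanal | CC(C=O)CO[Si](C)(C)C(C)(C)C | intermediate
4 | pent-1-en-3-one | CCC(=O)C=C | starting material
5 | (2S)-2-{[(tert-butyldimethylsilyl)oxy]methyl}-2-methyl-5-oxoheptanal (not isolated) | O=C[C@](C)(CO[Si](C)(C)C(C)(C)C)CCC(=O)CC | intermediate
6 | (4R)-4-{[(tert-butyldimethylsilyl)oxy]methyl}-2,4-dimethylcyclohex-2-en-1-one | CC1=C[C@](C)(CO[Si](C)(C)C(C)(C)C)CCC1=O | intermediate
7 | (1S,4R)-4-{[(tert-butyldimethylsilyl)oxy]methyl}-2,4-dimethylcyclohex-2-en-1-ol | CC1=C[C@](C)(CO[Si](C)(C)C(C)(C)C)CC[C@@H]1O | intermediate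
8 | triethyl orthoacetate | CCOC(C)(OCC)OCC | starting material
9 | 1-ethoxyvinyl ether of 7, mixed ketene acetal (not isolated) | CC1=C[C@](C)(CO[Si](C)(C)C(C)(C)C)CC[C@@H]1OC(=C)OCC | intermediate
10 | ethyl 2-[(1S,6R)-6-{[(tert-butyldimethylsilyl)oxy]methyl}-2,6-dimethylcyclohex-2-en-1-yl]acetate | CCOC(=O)C[C@@H]1[C@](C)(CO[Si](C)(C)C(C)(C)C)CCC=C1C | intermediate
11 | 2-[(1S,6R)-6-{[(tert-butyldimethylsilyl)oxy]methyl}-2,6-dimethylcyclohex-2-en-1-yl]ethan-1-ol | OCC[C@@H]1[C@](C)(CO[Si](C)(C)C(C)(C)C)CCC=C1C | intermediate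
12 | 2-[(1S,6R)-6-{[(tert-butyldimethylsilyl)oxy]methyl}-2,6-dimethylcyclohex-2-en-1-yl]ethyl iodide | ICC[C@@H]1[C@](C)(CO[Si](C)(C)C(C)(C)C)CCC=C1C | intermediate
13 | 1,3-dithiane | C1CSCSC1 | starting material
14 | 2-lithio-1,3-dithiane (not isolated) | [Li]C1SCCCS1 | intermediate
15 | 2-{2-[(1S,6R)-6-{[(tert-butyldimethylsilyl)oxy]methyl}-2,6-dimethylcyclohex-2-en-1-yl]ethyl}-1,3-dithiane | S1CCCSC1CC[C@@H]2[C@](C)(CO[Si](C)(C)C(C)(C)C)CCC=C2C | intermediate
16 | 2-lithio derivative of 15 (not isolated) | [Li]C1(SCCCS1)CC[C@@H]2[C@](C)(CO[Si](C)(C)C(C)(C)C)CCC=C2C | intermediate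
17 | 2-{2-[(1S,6R)-6-{[(tert-butyldimethylsilyl)oxy]methyl}-2,6-dimethylcyclohex-2-en-1-yl]ethyl}-1,3-dithiane-2-carbaldehyde | O=CC1(SCCCS1)CC[C@@H]2[C@](C)(CO[Si](C)(C)C(C)(C)C)CCC=C2C | intermediate
18 | methyl 2-(triphenylphosphoranylidene)acetate | COC(=O)C=P(c1ccccc1)(c1ccccc1)c1ccccc1 | starting material
19 | methyl (E)-3-(2-{2-[(1S,6R)-6-{[(tert-butyldimethylsilyl)oxy]methyl}-2,6-dimethylcyclohex-2-en-1-yl]ethyl}-1,3-dithian-2-yl)prop-2-enoate | COC(=O)/C=C/C1(SCCCS1)CC[C@@H]2[C@](C)(CO[Si](C)(C)C(C)(C)C)CCC=C2C | intermediate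
20 | methyl (E)-3-(2-{2-[(1S,6R)-6-{[(tert-butyldimethylsilyl)oxy]methyl}-2,6-dimethylcyclohex-2-en-1-yl]ethyl}-1,3-dioxolan-2-yl)prop-2-enoate (key-step precursor) | COC(=O)/C=C/C1(OCCO1)CC[C@@H]2[C@](C)(CO[Si](C)(C)C(C)(C)C)CCC=C2C | intermediate
21 | methyl (4R,5S,9S,10R)-19-[(tert-butyldimethylsilyl)oxy]-8,8-(ethylenedioxy)-13,14,15,16,17-pentanor-ent-labdan-12-oate (key-step product) | O1CCOC12CC[C@@H]3[C@](C)(CO[Si](C)(C)C(C)(C)C)CCC[C@@]3(C)[C@@H]2CC(=O)OC | intermediate
22 | (4R,5S,9S,10R)-19-[(tert-butyldimethylsilyl)oxy]-8,8-(ethylenedioxy)-13,14,15,16,17-pentanor-ent-labdan-12-ol | O1CCOC12CC[C@@H]3[C@](C)(CO[Si](C)(C)C(C)(C)C)CCC[C@@]3(C)[C@@H]2CCO | intermediate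
23 | (4R,5S,9S,10R)-19-[(tert-butyldimethylsilyl)oxy]-8,8-(ethylenedioxy)-12-iodo-13,14,15,16,17-pentanor-ent-labdane | O1CCOC12CC[C@@H]3[C@](C)(CO[Si](C)(C)C(C)(C)C)CCC[C@@]3(C)[C@@H]2CCI | intermediate
24 | 4-bromofuran-2(5H)-one | BrC1=CC(=O)OC1 | starting material
25 | C12 alkylzinc iodide from 23 (not isolated) | O1CCOC12CC[C@@H]3[C@](C)(CO[Si](C)(C)C(C)(C)C)CCC[C@@]3(C)[C@@H]2CC[Zn]I | intermediate
26 | (4R,5S,9S,10R)-19-[(tert-butyldimethylsilyl)oxy]-8,8-(ethylenedioxy)-17-nor-ent-labd-13-en-15,16-olide | O1CCOC12CC[C@@H]3[C@](C)(CO[Si](C)(C)C(C)(C)C)CCC[C@@]3(C)[C@@H]2CCC4=CC(=O)OC4 | intermediate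
27 | (4R,5S,9S,10R)-19-hydroxy-8-oxo-17-nor-ent-labd-13-en-15,16-olide | O=C1CC[C@@H]2[C@](C)(CO)CCC[C@@]2(C)[C@@H]1CCC1=CC(=O)OC1 | intermediate
28 | (4R,5S,9S,10R)-19-acetoxy-8-oxo-17-nor-ent-labd-13-en-15,16-olide | O=C1CC[C@@H]2[C@](C)(COC(C)=O)CCC[C@@]2(C)[C@@H]1CCC1=CC(=O)OC1 | intermediate
29 | (4R,5S,9R,10S)-19-acetoxy-ent-labda-8(17),13-dien-15,16-olide | C=C1CC[C@@H]2[C@](C)(COC(C)=O)CCC[C@@]2(C)[C@@H]1CCC1=CC(=O)OC1 | target

Total step count: 18. Longest linear sequence: 18 steps (1 → 29).

Steps most likely to fail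

1. Step 12 (key step).
- **What may go wrong:** the C10 radical may be quenched by a second hydrogen transfer (net hydrogenation of C1=C10), or the iron hydride may reduce the enoate, before the crowded C9–C10 bond forms.
- **Fallback:** radical generation is separated from hydride chemistry. Setting out from 20, Mukaiyama hydration (Mn(dpm)3, PhSiH3, O2, i-PrOH), in which oxygen captures the C10 radical faster than it cyclises, should give the C10 tertiary alcohol F1 (either epimer serves). Acylation with methyl chlorooxoacetate (Et3N, 4-(dimethylamino)pyridine) gives the methyl oxalate F2. One equivalent of aqueous CsOH cleaves the far more reactive oxalate methyl ester to the cesium oxalate F3. Visible-light photoredox double decarboxylation ([Ir(dF(CF3)ppy)2(dtbbpy)]PF6, H2O, DME/DMF, blue LEDs, 60 °C) then releases the same C10 radical in a medium free of hydrogen-atom donors. The same 6-exo closure comes back to the route at 21.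

2. Step 3.
- **What may go wrong:** the two enamine faces may be poorly discriminated, because CH3 and CH2OTBS must be told apart, which would give low enantiomeric purity at C4.
- **Fallback:** resolution through reagent-controlled reduction replaces asymmetric C–C bond formation. From 3 and 4, pyrrolidine/AcOH catalysis gives the racemic keto aldehyde F4, which KOH closes to the racemic enone F5. The reduction conditions of step 4 convert both enantiomers into (1S) carbinols, namely 7 and the (1S,4S) trans alcohol F6. These are diastereomers and can be separated by chromatography. The route is rejoined at 7 at the cost of half the material.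

3. Step 15.
- **What may go wrong:** β-hydride elimination or protodemetalation of the alkyl metal species, or consumption of the electrophilic bromobutenolide by side reactions, may outrun C12–C13 bond formation.
- **Fallback:** the butenolide is built on the chain without palladium. From 23, alkylation of 2-lithio-1,3-dithiane 14 gives the C12-dithiane F7. n-BuLi converts it into its 2-lithio derivative F8, which paraformaldehyde traps as the hydroxymethyl dithiane F9. Neutral dethioacetalisation (MeI, CaCO3, aq. MeCN) spares the dioxolane and gives the α-hydroxy ketone F10. Ph3P=C=C=O (Bestmann ylide, toluene, 90 °C) acylates the hydroxyl to the ester ylide F11, whose intramolecular Wittig reaction closes the ring and returns to the route at 26.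

Further compounds
F1 | step 12 | C10 tertiary alcohol of 20 (C10 epimers) | COC(=O)/C=C/C1(OCCO1)CC[C@@H]2[C@](C)(CO[Si](C)(C)C(C)(C)C)CCCC2(C)O
F2 | step 12 | C10 methyl oxalate of F1 | COC(=O)/C=C/C1(OCCO1)CC[C@@H]2[C@](C)(CO[Si](C)(C)C(C)(C)C)CCCC2(C)OC(=O)C(=O)OC
F3 | step 12 | C10 cesium oxalate | COC(=O)/C=C/C1(OCCO1)CC[C@@H]2[C@](C)(CO[Si](C)(C)C(C)(C)C)CCCC2(C)OC(=O)C(=O)[O-].[Cs+]
F4 | step 3 | rac-2-{[(tert-butyldimethylsilyl)oxy]methyl}-2-methyl-5-oxoheptanal | O=CC(C)(CO[Si](C)(C)C(C)(C)C)CCC(=O)CC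
F5 | step 3 | rac-4-{[(tert-butyldimethylsilyl)oxy]methyl}-2,4-dimethylcyclohex-2-en-1-one | CC1=CC(C)(CO[Si](C)(C)C(C)(C)C)CCC1=O
F6 | step 3 | (1S,4S)-4-{[(tert-butyldimethylsilyl)oxy]methyl}-2,4-dimethylcyclohex-2-en-1-ol | CC1=C[C@@](C)(CO[Si](C)(C)C(C)(C)C)CC[C@@H]1O
F7 | step 15 | 2-alkyl-1,3-dithiane from 23 (dithiane carbon = C13) | O1CCOC12CC[C@@H]3[C@](C)(CO[Si](C)(C)C(C)(C)C)CCC[C@@]3(C)[C@@H]2CCC4SCCCS4
F8 | step 15 | 2-lithio derivative of F7 | O1CCOC12CC[C@@H]3[C@](C)(CO[Si](C)(C)C(C)(C)C)CCC[C@@]3(C)[C@@H]2CCC4([Li])SCCCS4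
F9 | step 15 | 2-alkyl-2-(hydroxymethyl)-1,3-dithiane | O1CCOC12CC[C@@H]3[C@](C)(CO[Si](C)(C)C(C)(C)C)CCC[C@@]3(C)[C@@H]2CCC4(CO)SCCCS4
F10 | step 15 | C13 ketone with C16 hydroxyl (α-hydroxy ketone) | O1CCOC12CC[C@@H]3[C@](C)(CO[Si](C)(C)C(C)(C)C)CCC[C@@]3(C)[C@@H]2CCC(=O)CO
F11 | step 15 | (triphenylphosphoranylidene)acetate ester of F10 | O1CCOC12CC[C@@H]3[C@](C)(CO[Si](C)(C)C(C)(C)C)CCC[C@@]3(C)[C@@H]2CCC(=O)COC(=O)C=P(c4ccccc4)(c4ccccc4)c4ccccc4
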